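## Retrosynthetic overview

- The plan rests on one feature: O2' of ring B is separated from C4 only by C2', C1' and C3, so O2', C2', C1', C3 and C4 can form a benzofuran-2(3H)-one. C4 is therefore stored as the lactone of the very phenol that the target needs free.
- Ring C is closed last, by the C4–C4a bond: an aryl anion at C4a of ring A, tethered through O1–C2, takes the acyl carbon from O2' (lactone 17 → chromanone 20), and mild acid then gives target 21.
- Lactone 17 comes from the C1'–C3 bond: an enantioselective Friedel–Crafts hydroxyalkylation of phenol 9 by aryloxypyruvate 13 sets C3, followed by lactonisation and silylation.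
- Phenol 9 comes from o-vanillin (Baeyer–Villiger oxidation fixes which oxygen is free; methoxy-directed lithiation places the prenyl group). Keto ester 13 comes from 4-bromoresorcinol and ethyl bromopyruvate.
- Ring order: rings A and B are bought, the temporary lactone ring forms in step 10, ring C forms in step 12.

Key step: step 12

Remarks on the chemistry:
- O3' is masked as a MOM ether before the C1'–C3 bond is made. A free C3' hydroxyl is para to C6' and would open a second site of attack, and the free catechol would chelate the catalyst.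
- The tertiary C3 hydroxyl is carried as a triethylsilyl ether. It goes onto the hindered α-hydroxy lactone without strong base and comes off without forcing acid.
- The sense of induction in step 8 is assigned by analogy with additions to pyruvate esters chelated on the same copper bis(oxazoline) catalyst. If the sense found is the reverse, the (S,S) ligand is used and nothing else changes. (R,R)-t-Bu-box is 2,2'-(propane-2,2-diyl)bis[(4R)-4-tert-butyl-4,5-dihydro-1,3-oxazole].

## Route

Step 1
Reactants: 1 2-hydroxy-3-methoxybenzaldehyde (o-vanillin)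
Product: 2 3-methoxy-2-(methoxymethoxy)benzaldehyde
Conditions: MOMCl, i-Pr2NEt, CH2Cl2, 0 °C → rt
Reagents that add atoms: chloromethyl methyl ether (MOMCl), COCCl
Why: Williamson-type O-alkylation of the phenol by the chloromethyl ether under amine base, the aldehyde being inert.

Step 2
Reactants: 2 3-methoxy-2-(methoxymethoxy)benzaldehyde
Product: 4 3-methoxy-2-(methoxymethoxy)phenol, via aryl formate 3 (not isolated)
Conditions: mCPBA, CH2Cl2, 0 °C → rt; then K2CO3 (cat.), MeOH, rt
Reagents that add atoms: 3-chloroperoxybenzoic acid (mCPBA), OOC(=O)c1cccc(Cl)c1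
Why: Baeyer–Villiger oxidation of an electron-rich benzaldehyde, in which the oxygenated aryl group migrates to give the formate, followed by base-catalysed methanolysis, so that the free hydroxyl is unambiguously the future O2'.

Step 3
Reactants: 4 3-methoxy-2-(methoxymethoxy)phenol
Product: 5 [3-methoxy-2-(methoxymethoxy)phenoxy]triisopropylsilane
Conditions: TIPSCl, imidazole, DMF, rt
Reagents that add atoms: chlorotriisopropylsilane (TIPSCl), CC(C)[Si](Cl)(C(C)C)C(C)C
Why: Standard silylation of a phenol, which installs a bulky ether that neither directs lithiation nor leaves its ortho position accessible.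

Step 4
Reactants: 5 [3-methoxy-2-(methoxymethoxy)phenoxy]triisopropylsilane; 6 1-bromo-3-methylbut-2-ene (prenyl bromide)
Product: 8 [3-methoxy-2-(methoxymethoxy)-4-(3-methylbut-2-en-1-yl)phenoxy]triisopropylsilane, via C4 aryllithium 7 (not isolated)
Conditions: n-BuLi, TMEDA, THF, 0 °C; then CuBr·SMe2 (10 mol %), 6, −78 °C → rt
Reagents that add atoms: none
Why: Directed ortho-metalation, in which the methoxyl is the only ether with a free and unshielded ortho position (the MOM ether has none, the silyl ether blocks C6), followed by copper-catalysed coupling of the aryllithium at the primary carbon of prenyl bromide to give the linear prenyl group.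

Step 5
Reactants: 8 [3-methoxy-2-(methoxymethoxy)-4-(3-methylbut-2-en-1-yl)phenoxy]triisopropylsilane
Product: 9 3-methoxy-2-(methoxymethoxy)-4-(3-methylbut-2-en-1-yl)phenol
Conditions: TBAF, AcOH, THF, 0 °C
Reagents that add atoms: none
Why: Fluoride-induced cleavage of the aryl silyl ether, buffered with acetic acid so that the electron-rich phenoxide is not exposed, with MOM ether and alkene inert.

Step 6
Reactants: 10 4-bromobenzene-1,3-diol (4-bromoresorcinol)
Product: 11 2-bromo-5-(methoxymethoxy)phenol
Conditions: MOMCl (1.0 equiv), i-Pr2NEt, CH2Cl2, −20 → 0 °C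
Reagents that add atoms: chloromethyl methyl ether (MOMCl), COCCl
Why: Mono-alkylation should favour the hydroxyl para to bromine, which is less hindered than the one ortho to bromine, and regioisomeric or doubly protected material would be removed by chromatography.

Step 7
Reactants: 11 2-bromo-5-(methoxymethoxy)phenol; 12 ethyl 3-bromo-2-oxopropanoate (ethyl bromopyruvate)
Product: 13 ethyl 3-[2-bromo-5-(methoxymethoxy)phenoxy]-2-oxopropanoate
Conditions: K2CO3, acetone, 0 °C → rt
Reagents that add atoms: none
Why: Williamson ether synthesis on a highly reactive α-bromo ketone, with mild carbonate base at low temperature to limit self-condensation, the keto ester being used promptly.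

Step 8
Reactants: 9 3-methoxy-2-(methoxymethoxy)-4-(3-methylbut-2-en-1-yl)phenol; 13 ethyl 3-[2-bromo-5-(methoxymethoxy)phenoxy]-2-oxopropanoate
Product: 14 ethyl (2S)-3-[2-bromo-5-(methoxymethoxy)phenoxy]-2-hydroxy-2-[2-hydroxy-4-methoxy-3-(methoxymethoxy)-5-(3-methylbut-2-en-1-yl)phenyl]propanoate
Conditions: Cu(OTf)2 (10 mol %), (R,R)-t-Bu-box (11 mol %), 4 Å MS, CH2Cl2, −20 °C → rt, under argon
Reagents that add atoms: none
Why: Enantioselective Friedel–Crafts hydroxyalkylation in which the keto ester chelates the chiral divalent copper complex through both carbonyl oxygens and the phenol attacks through C6, its only free position that is ortho to the hydroxyl and para to the methoxyl (C4 carries the prenyl group, C5 is meta to both), the (R,R) ligand being expected to expose the Re face of the ketone so that C3 is formed S.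

Step 9
Reactants: 14 ethyl (2S)-3-[2-bromo-5-(methoxymethoxy)phenoxy]-2-hydroxy-2-[2-hydroxy-4-methoxy-3-(methoxymethoxy)-5-(3-methylbut-2-en-1-yl)phenyl]propanoate
Product: 15 (2S)-3-[2-bromo-5-(methoxymethoxy)phenoxy]-2-hydroxy-2-[2-hydroxy-4-methoxy-3-(methoxymethoxy)-5-(3-methylbut-2-en-1-yl)phenyl]propanoic acid
Conditions: LiOH·H2O, THF/H2O, 0 °C → rt; then 1 M HCl to pH 4, 0 °C
Reagents that add atoms: water, O
Why: Saponification of an α-hydroxy ester assisted by the neighbouring phenoxide, at a carbon that has no hydrogen and cannot epimerise, any lactone already formed in step 8 being opened to the same acid.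

Step 10
Reactants: 15 (2S)-3-[2-bromo-5-(methoxymethoxy)phenoxy]-2-hydroxy-2-[2-hydroxy-4-methoxy-3-(methoxymethoxy)-5-(3-methylbut-2-en-1-yl)phenyl]propanoic acid
Product: 16 (3S)-3-{[2-bromo-5-(methoxymethoxy)phenoxy]methyl}-3-hydroxy-6-methoxy-7-(methoxymethoxy)-5-(3-methylbut-2-en-1-yl)-1-benzofuran-2(3H)-one
Conditions: EDC·HCl, DMAP (cat.), CH2Cl2, 0 °C → rt
Reagents that add atoms: none
Why: Carbodiimide-mediated (Steglich-type) lactonisation in which the activated acid is trapped by the ortho phenol in a 5-exo-trig closure under neutral conditions that spare the MOM ethers, the tertiary hydroxyl being unable to compete.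

Step 11
Reactants: 16 (3S)-3-{[2-bromo-5-(methoxymethoxy)phenoxy]methyl}-3-hydroxy-6-methoxy-7-(methoxymethoxy)-5-(3-methylbut-2-en-1-yl)-1-benzofuran-2(3H)-one
Product: 17 (3S)-3-{[2-bromo-5-(methoxymethoxy)phenoxy]methyl}-6-methoxy-7-(methoxymethoxy)-5-(3-methylbut-2-en-1-yl)-3-[(triethylsilyl)oxy]-1-benzofuran-2(3H)-one
Conditions: TESOTf, 2,6-lutidine, CH2Cl2, −78 → 0 °C
Reagents that add atoms: triethylsilyl trifluoromethanesulfonate (TESOTf), CC[Si](CC)(CC)OS(=O)(=O)C(F)(F)F
Why: Silylation of a hindered tertiary alcohol by a silyl triflate with a hindered pyridine base, under which the lactone (no α-hydrogen) and the MOM ethers should be stable at low temperature.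

Step 12
Reactants: 17 (3S)-3-{[2-bromo-5-(methoxymethoxy)phenoxy]methyl}-6-methoxy-7-(methoxymethoxy)-5-(3-methylbut-2-en-1-yl)-3-[(triethylsilyl)oxy]-1-benzofuran-2(3H)-one
Product: 20 (3S)-3-[2-hydroxy-4-methoxy-3-(methoxymethoxy)-5-(3-methylbut-2-en-1-yl)phenyl]-7-(methoxymethoxy)-3-[(triethylsilyl)oxy]-2,3-dihydro-4H-chromen-4-one, via C4a aryllithium 18 (not isolated), via cis-fused lithium alkoxide 19 (not isolated)
Conditions: t-BuLi (2.05 equiv), THF, −100 → −78 °C; then AcOH, −78 °C
Reagents that add atoms: none
Why: Two equivalents of t-BuLi exchange the C4a bromine (the second destroys the tert-butyl bromide formed), the aryllithium 18 adds to the lactone carbonyl held beside it by the O1–C2–C3 tether, and the cis-fused tetrahedral alkoxide 19 collapses by expelling the C2' phenoxide, so that the C4–C4a bond and ring C are formed while the five-membered lactone is given up. The closest known reaction type is the Parham cyclisation, halogen–lithium exchange followed by intramolecular acylation of the aryllithium by an ester or lactone. Ring C closes in a 6-exo-trig mode, the aryl carbon attacking from the face of C3 that bears the CH2O tether, opposite to the silyl ether. No stereocentre is formed, and C3, which has no hydrogen and keeps all four of its bonds, stays S. The step needs exchange to outrun addition of t-BuLi to the aryl ester and needs the new ketone to escape a second addition; the first should follow from the very fast exchange of an aryl bromide flanked by an ether oxygen at −100 °C and from the shielding of the carbonyl by the fully substituted C3, the second from the absence of any organolithium once the intramolecular transfer is over and from the acid quench at −78 °C. Six-membered closure is the only one possible, because the lactone carbonyl is the sole electrophile within reach of C4a.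

Step 13
Reactants: 20 (3S)-3-[2-hydroxy-4-methoxy-3-(methoxymethoxy)-5-(3-methylbut-2-en-1-yl)phenyl]-7-(methoxymethoxy)-3-[(triethylsilyl)oxy]-2,3-dihydro-4H-chromen-4-one
Product: 21 (3S)-3-[2,3-dihydroxy-4-methoxy-5-(3-methylbut-2-en-1-yl)phenyl]-3,7-dihydroxy-2,3-dihydro-4H-chromen-4-one (target)
Conditions: HCl (1.25 M in MeOH), THF, 0 °C → rt, under argon
Reagents that add atoms: none
Why: Acid-catalysed acetal exchange of the two aryl MOM ethers and solvolysis of the silyl ether, under conditions mild enough that the prenyl group (no ortho hydroxyl to cyclise onto) and the tertiary ketol should survive, the C3–O bond never being broken so that the S configuration is kept.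

## Compound list

1 | 2-hydroxy-3-methoxybenzaldehyde (o-vanillin) | COc1cccc(C=O)c1O | starting material
2 | 3-methoxy-2-(methoxymethoxy)benzaldehyde | COc1cccc(C=O)c1OCOC | intermediate
3 | 3-methoxy-2-(methoxymethoxy)phenyl formate | COc1cccc(OC=O)c1OCOC | intermediate
4 | 3-methoxy-2-(methoxymethoxy)phenol | COc1cccc(O)c1OCOC | intermediate
5 | [3-methoxy-2-(methoxymethoxy)phenoxy]triisopropylsilane | COc1cccc(O[Si](C(C)C)(C(C)C)C(C)C)c1OCOC | intermediate
6 | 1-bromo-3-methylbut-2-ene (prenyl bromide) | CC(C)=CCBr | starting material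
7 | {2-methoxy-3-(methoxymethoxy)-4-[(triisopropylsilyl)oxy]phenyl}lithium | COc1c([Li])ccc(O[Si](C(C)C)(C(C)C)C(C)C)c1OCOC | intermediate
8 | [3-methoxy-2-(methoxymethoxy)-4-(3-methylbut-2-en-1-yl)phenoxy]triisopropylsilane | COc1c(CC=C(C)C)ccc(O[Si](C(C)C)(C(C)C)C(C)C)c1OCOC | intermediate
9 | 3-methoxy-2-(methoxymethoxy)-4-(3-methylbut-2-en-1-yl)phenol | COc1c(CC=C(C)C)ccc(O)c1OCOC | intermediate
10 | 4-bromobenzene-1,3-diol (4-bromoresorcinol) | Oc1ccc(Br)c(O)c1 | starting material
11 | 2-bromo-5-(methoxymethoxy)phenol | COCOc1ccc(Br)c(O)c1 | intermediate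
12 | ethyl 3-bromo-2-oxopropanoate (ethyl bromopyruvate) | CCOC(=O)C(=O)CBr | starting material
13 | ethyl 3-[2-bromo-5-(methoxymethoxy)phenoxy]-2-oxopropanoate | CCOC(=O)C(=O)COc1cc(OCOC)ccc1Br | intermediate
14 | ethyl (2S)-3-[2-bromo-5-(methoxymethoxy)phenoxy]-2-hydroxy-2-[2-hydroxy-4-methoxy-3-(methoxymethoxy)-5-(3-methylbut-2-en-1-yl)phenyl]propanoate | COc1c(CC=C(C)C)cc(c(O)c1OCOC)[C@](O)(COc1cc(OCOC)ccc1Br)C(=O)OCC | intermediate
15 | (2S)-3-[2-bromo-5-(methoxymethoxy)phenoxy]-2-hydroxy-2-[2-hydroxy-4-methoxy-3-(methoxymethoxy)-5-(3-methylbut-2-en-1-yl)phenyl]propanoic acid | COc1c(CC=C(C)C)cc(c(O)c1OCOC)[C@](O)(COc1cc(OCOC)ccc1Br)C(=O)O | intermediate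
16 | (3S)-3-{[2-bromo-5-(methoxymethoxy)phenoxy]methyl}-3-hydroxy-6-methoxy-7-(methoxymethoxy)-5-(3-methylbut-2-en-1-yl)-1-benzofuran-2(3H)-one | COc1c(CC=C(C)C)cc2c(OC(=O)[C@@]2(O)COc3cc(OCOC)ccc3Br)c1OCOC | intermediate
17 | (3S)-3-{[2-bromo-5-(methoxymethoxy)phenoxy]methyl}-6-methoxy-7-(methoxymethoxy)-5-(3-methylbut-2-en-1-yl)-3-[(triethylsilyl)oxy]-1-benzofuran-2(3H)-one | COc1c(CC=C(C)C)cc2c(OC(=O)[C@@]2(O[Si](CC)(CC)CC)COc3cc(OCOC)ccc3Br)c1OCOC | intermediate
18 | lactone 17 with lithium in place of bromine at C4a of ring A, C3 unchanged (S) | COc1c(CC=C(C)C)cc2c(OC(=O)[C@@]2(O[Si](CC)(CC)CC)COc3cc(OCOC)ccc3[Li])c1OCOC | intermediate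
19 | lithium alkoxide of the cis-fused tetrahedral adduct: the former lactone carbon C4 carries O2', O−, C3 and C4a; O− and OSiEt3 on the same face; C3 as in 17 | [Li+].COc1c(CC=C(C)C)cc2c(c1OCOC)O[C@@]1([O-])c3ccc(OCOC)cc3OC[C@@]21O[Si](CC)(CC)CC | intermediate
20 | (3S)-3-[2-hydroxy-4-methoxy-3-(methoxymethoxy)-5-(3-methylbut-2-en-1-yl)phenyl]-7-(methoxymethoxy)-3-[(triethylsilyl)oxy]-2,3-dihydro-4H-chromen-4-one | COc1c(CC=C(C)C)cc([C@]2(O[Si](CC)(CC)CC)COc3cc(OCOC)ccc3C2=O)c(O)c1OCOC | intermediate
21 | (3S)-3-[2,3-dihydroxy-4-methoxy-5-(3-methylbut-2-en-1-yl)phenyl]-3,7-dihydroxy-2,3-dihydro-4H-chromen-4-one | COc1c(CC=C(C)C)cc([C@]2(O)COc3cc(O)ccc3C2=O)c(O)c1O | target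

## Step count and risks

Total step count: 13. Longest linear sequence: 11 (steps 1–5 and 8–13); steps 6 and 7 form the second branch.

Steps most likely to fail:

1. Step 8. The ketone of 13 is less electrophilic than the trifluoropyruvates usually used in such additions, so the reaction may be slow and facial control incomplete. The divalent copper salt may also oxidise the electron-rich phenol, or 13 may cyclodehydrate onto its own ring A.
Fallback (stereocentre by resolution instead of catalysis), setting out from 9 and returning at 15: phenol 9 is converted into its bromomagnesium phenoxide (EtMgBr, toluene/CH2Cl2, 0 °C) and treated with 13. This ortho-specific hydroxyalkylation of a metal phenoxide should give the racemic hydroxy ester F1. Saponification as in step 9 gives the racemic acid F2. Fractional crystallisation with (R)-1-phenylethylamine separates the salt of the (S)-acid F3 from the salt of the (R)-acid F4. Which salt is the less soluble has to be found, and the (S)-amine is the alternative. Acidification of F3 gives 15.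

2. Step 12. t-BuLi may add to the aryl ester before exchange, or aryllithium 18 may be protonated before it cyclises, which would give debrominated lactone.
Fallback (a different acyl acceptor), setting out from 17 and returning at 21: the lactone is opened with the chloromagnesium amide of N,O-dimethylhydroxylamine (MeNH(OMe)·HCl, i-PrMgCl, THF, −20 °C) to the N-methoxy-N-methyl amide with free C2' phenol F5. The phenol is protected (MOMCl, i-Pr2NEt, CH2Cl2) to give the tetra-protected amide F6. Bromine–lithium exchange (t-BuLi, THF, −78 °C) followed by Parham cyclisation onto the amide, whose chelated tetrahedral intermediate cannot take up a second nucleophile, gives the fully protected chromanone F7. The conditions of step 13 remove the silyl ether and all three MOM ethers and give 21.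

3. Step 7. Ethyl bromopyruvate may self-condense under base, or the phenoxide may attack the ketone instead of displacing bromide, and the product may enolise.
Fallback (oxidation state adjusted after the ether is made), setting out from 11 and returning at 13: phenol 11 opens racemic ethyl oxirane-2-carboxylate at its CH2 terminus (CsF cat., DMF, 60 °C) to give the racemic hydroxy ester F8. Oxidation of its secondary alcohol with DMP (the triacetoxy periodinane, CH2Cl2, rt) gives 13.

## Further compounds

F1 | step 8 | racemic ethyl 3-[2-bromo-5-(methoxymethoxy)phenoxy]-2-hydroxy-2-[2-hydroxy-4-methoxy-3-(methoxymethoxy)-5-(3-methylbut-2-en-1-yl)phenyl]propanoate | COc1c(CC=C(C)C)cc(c(O)c1OCOC)C(O)(COc1cc(OCOC)ccc1Br)C(=O)OCC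
F2 | step 8 | racemic 3-[2-bromo-5-(methoxymethoxy)phenoxy]-2-hydroxy-2-[2-hydroxy-4-methoxy-3-(methoxymethoxy)-5-(3-methylbut-2-en-1-yl)phenyl]propanoic acid | COc1c(CC=C(C)C)cc(c(O)c1OCOC)C(O)(COc1cc(OCOC)ccc1Br)C(=O)O
F3 | step 8 | (R)-1-phenylethylammonium salt of the (2S)-acid 15 | COc1c(CC=C(C)C)cc(c(O)c1OCOC)[C@](O)(COc1cc(OCOC)ccc1Br)C(=O)[O-].C[C@@H]([NH3+])c1ccccc1
F4 | step 8 | (R)-1-phenylethylammonium salt of the (2R)-acid | COc1c(CC=C(C)C)cc(c(O)c1OCOC)[C@@](O)(COc1cc(OCOC)ccc1Br)C(=O)[O-].C[C@@H]([NH3+])c1ccccc1
F5 | step 12 | (2S)-3-[2-bromo-5-(methoxymethoxy)phenoxy]-2-[2-hydroxy-4-methoxy-3-(methoxymethoxy)-5-(3-methylbut-2-en-1-yl)phenyl]-N-methoxy-N-methyl-2-[(triethylsilyl)oxy]propanamide | COc1c(CC=C(C)C)cc(c(O)c1OCOC)[C@](O[Si](CC)(CC)CC)(COc1cc(OCOC)ccc1Br)C(=O)N(C)OC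
F6 | step 12 | (2S)-3-[2-bromo-5-(methoxymethoxy)phenoxy]-N-methoxy-2-[4-methoxy-2,3-bis(methoxymethoxy)-5-(3-methylbut-2-en-1-yl)phenyl]-N-methyl-2-[(triethylsilyl)oxy]propanamide | COc1c(CC=C(C)C)cc(c(OCOC)c1OCOC)[C@](O[Si](CC)(CC)CC)(COc1cc(OCOC)ccc1Br)C(=O)N(C)OC
F7 | step 12 | (3S)-3-[4-methoxy-2,3-bis(methoxymethoxy)-5-(3-methylbut-2-en-1-yl)phenyl]-7-(methoxymethoxy)-3-[(triethylsilyl)oxy]-2,3-dihydro-4H-chromen-4-one | COc1c(CC=C(C)C)cc([C@]2(O[Si](CC)(CC)CC)COc3cc(OCOC)ccc3C2=O)c(OCOC)c1OCOC
F8 | step 7 | racemic ethyl 3-[2-bromo-5-(methoxymethoxy)phenoxy]-2-hydroxypropanoate | CCOC(=O)C(O)COc1cc(OCOC)ccc1Br
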